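**Strategy**

Ring numbering: C1 ketone, C2=C3, C4 tertiary carbinol, C5, C6 secondary carbinol. The ring is opened at C1–C2. The plan exploits the 1,4-relationship of the C4 hydroxyl and the C1 ketone in the cyclohexenone ring: in the precursor they are tied as a γ-lactone (O–C1–C6–C5–C4) whose C4 also carries the C17 chain and a (Z)-2-iodoethenyl group (C3=C2). Iodine–lithium exchange makes C2 a nucleophile that attacks its own lactone carbonyl; in one operation the carbocycle closes, the lactone opens, and enone and free tertiary alcohol appear. C6 comes from (S)-malic acid; C4 is set by 1,3-induction when the chain Grignard reagent adds to an ynone.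

Key step: step 8

Remark: compounds 1, 4 (the acetonide of (S)-malic acid) and 6 are taken as purchasable; should 4 not be at hand, (S)-malic acid, 2,2-dimethoxypropane and TsOH give it in one step.

**Route**

Step 1
Reactants: 1 (Z)-heptadec-10-enoic acid
Product: 2 (Z)-heptadec-10-en-1-ol
Conditions: LiAlH4, THF, 0 °C to rt; then H2O
Reagents that add atoms: none
Why: LiAlH4 reduction of the carboxylic acid to the primary alcohol should leave the isolated Z alkene untouched, and no stereocentre is involved.

Step 2
Reactants: 2 (Z)-heptadec-10-en-1-ol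
Product: 3 (Z)-1-bromoheptadec-10-ene
Conditions: CBr4, PPh3, CH2Cl2, 0 °C
Reagents that add atoms: carbon tetrabromide, BrC(Br)(Br)Br
Why: Appel reaction, in which the alcohol is activated as an alkoxyphosphonium ion and displaced by bromide under neutral conditions, so the Z alkene should neither migrate nor isomerise.

Step 3
Reactants: 4 (S)-2-(2,2-dimethyl-5-oxo-1,3-dioxolan-4-yl)acetic acid
Product: 5 (S)-2-(2,2-dimethyl-5-oxo-1,3-dioxolan-4-yl)acetyl chloride
Conditions: (COCl)2, DMF (cat.), CH2Cl2, 0 °C to rt; volatiles removed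
Reagents that add atoms: oxalyl chloride, ClC(=O)C(Cl)=O
Why: acid chloride formation through the chloroiminium species from DMF proceeds without base, so the acylal ring and its stereocentre (the later C6) should be unaffected.

Step 4
Reactants: 5 (S)-2-(2,2-dimethyl-5-oxo-1,3-dioxolan-4-yl)acetyl chloride; 6 tributyl[(trimethylsilyl)ethynyl]stannane
Product: 7 (5S)-2,2-dimethyl-5-[2-oxo-4-(trimethylsilyl)but-3-yn-1-yl]-1,3-dioxolan-4-one
Conditions: PdCl2(PPh3)2 (cat.), 1,2-dichloroethane, 50 °C
Reagents that add atoms: none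
Why: acyl Stille coupling (oxidative addition of zerovalent palladium into the C–Cl bond, transfer of the alkynyl group from tin in preference to butyl, reductive elimination) should give the ynone without acid or base, as the acylal and the β-oxygenated ketone require, and does not touch the stereocentre.

Step 5
Reactants: 3 (Z)-1-bromoheptadec-10-ene; 7 (5S)-2,2-dimethyl-5-[2-oxo-4-(trimethylsilyl)but-3-yn-1-yl]-1,3-dioxolan-4-one
Product: 10 (3S,5R)-5-[(Z)-heptadec-10-en-1-yl]-3-hydroxy-5-[(trimethylsilyl)ethynyl]oxolan-2-one, via (Z)-heptadec-10-enylmagnesium bromide 8 (not isolated), via bromomagnesium alkoxide adduct 9 (not isolated)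
Conditions: 3, Mg, Et2O, reflux; then 7, MgBr2·OEt2, CH2Cl2, −78 °C to rt; aq NH4Cl
Reagents that add atoms: none
Why: Grignard 1,2-addition to the ynone carbonyl, which at −78 °C is far more electrophilic than the dioxolanone carbonyl and whose silylated terminus blocks conjugate addition; C4 is set by 1,3-induction from C6 (1,3-chelation model: magnesium bridges the ketone oxygen and the C6 oxygen, the chain enters axially, anti to the C6 carbonyl substituent, and the slim alkynyl group lets the ketone behave like an aldehyde), which should favour the (5R) lactone with chain and hydroxyl cis; on warming, alkoxide 9 attacks the activated dioxolanone carbonyl (5-exo-trig transacylation), acetone is lost and the γ-lactone with free C6 hydroxyl results, any C4 epimer being removable by chromatography at this stage.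

Step 6
Reactants: 10 (3S,5R)-5-[(Z)-heptadec-10-en-1-yl]-3-hydroxy-5-[(trimethylsilyl)ethynyl]oxolan-2-one
Product: 11 (3S,5R)-5-[(Z)-heptadec-10-en-1-yl]-3-hydroxy-5-(iodoethynyl)oxolan-2-one
Conditions: N-iodosuccinimide, AgNO3 (cat.), acetone, rt, dark
Reagents that add atoms: N-iodosuccinimide, O=C1CCC(=O)N1I
Why: silver-catalysed iododesilylation converts the alkynylsilane via a silver acetylide into the 1-iodoalkyne under neutral conditions that should spare the lactone, the free hydroxyl and the chain alkene.

Step 7
Reactants: 11 (3S,5R)-5-[(Z)-heptadec-10-en-1-yl]-3-hydroxy-5-(iodoethynyl)oxolan-2-one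
Product: 12 (3S,5R)-5-[(Z)-heptadec-10-en-1-yl]-3-hydroxy-5-[(Z)-2-iodoethenyl]oxolan-2-one
Conditions: 2-nitrobenzenesulfonylhydrazide, Et3N, THF/i-PrOH, rt
Reagents that add atoms: none
Why: diimide reduction, in which diimide generated in situ transfers two hydrogen atoms in a concerted syn fashion to the iodoalkyne, should give the (Z)-iodoalkene without hydrogenolysis of the C–I bond; the polarised iodoalkyne should react faster than the unactivated internal cis alkene of the chain, and the reagent is limited accordingly.

Step 8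
Reactants: 12 (3S,5R)-5-[(Z)-heptadec-10-en-1-yl]-3-hydroxy-5-[(Z)-2-iodoethenyl]oxolan-2-one
Product: 15 (4R,6S)-4-[(Z)-heptadec-10-en-1-yl]-4,6-dihydroxycyclohex-2-en-1-one, via alkenyllithium alkoxide 13 (not isolated), via bridged dilithium hemiketal dialkoxide 14 (not isolated)
Conditions: MeLi (1.0 equiv), THF/Et2O, −78 °C; t-BuLi (2.1 equiv), −100 °C to −40 °C, high dilution; AcOH, −78 °C
Reagents that add atoms: none
Why: Proposed new method: after MeLi has turned the C6 hydroxyl into its lithium alkoxide, iodine–lithium exchange gives the configurationally stable (Z)-alkenyllithium 13, whose carbanionic C2 is held above the lactone carbonyl C1; addition gives the bridged tetrahedral alkoxide 14, which collapses by cleavage of the C1–O(ring) bond, so that the C1–C2 bond, the enone and the free C4 hydroxyl arise in one operation. The closest known reaction type is the Parham-type cyclisation (halogen–lithium exchange followed by intramolecular acyl substitution at an ester), supported by the known opening of 7-oxabicyclo[2.2.1]heptenes that carry a bridgehead oxygen to 4-hydroxycyclohex-2-enones; new is that the nucleophile sits on the alkoxy carbon of a lactone, so that the tetrahedral intermediate is bicyclic. The carbocycle closes in the 6-exo-trig mode (C2 onto C1=O) across the five-membered lactone, whose ring oxygen becomes the one-atom bridge of 14 and is then released as the C4 alkoxide. No stereocentre of the product is formed here: C4 and C6 are carried over from 12, the transient bridgehead C1 can only have the configuration the bicycle allows, and the C2=C3 geometry is fixed by the ring. The step needs exchange to outrun attack of t-BuLi on the lactone, and addition to outrun proton transfer from C6–H: the first is secured by the speed of iodine–lithium exchange at −100 °C, the second by the C6 alkoxide (removal of H6 would give a dianion) and by the Z geometry that places C2 within bonding distance of C1. The strain of 14 is offset by the change from a C–Li to an O–Li bond and is released when the bridge opens; should 14 survive until the quench, its hemiketal opens to 15 on protonation.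

**Compound list**

1 | (Z)-heptadec-10-enoic acid | CCCCCC/C=C\CCCCCCCCC(=O)O | starting material
2 | (Z)-heptadec-10-en-1-ol | CCCCCC/C=C\CCCCCCCCCO | intermediate
3 | (Z)-1-bromoheptadec-10-ene | CCCCCC/C=C\CCCCCCCCCBr | intermediate
4 | (S)-2-(2,2-dimethyl-5-oxo-1,3-dioxolan-4-yl)acetic acid (acetonide of (S)-malic acid) | OC(=O)C[C@@H]1OC(C)(C)OC1=O | starting material
5 | (S)-2-(2,2-dimethyl-5-oxo-1,3-dioxolan-4-yl)acetyl chloride | ClC(=O)C[C@@H]1OC(C)(C)OC1=O | intermediate
6 | tributyl[(trimethylsilyl)ethynyl]stannane | CCCC[Sn](CCCC)(CCCC)C#C[Si](C)(C)C | starting material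
7 | (5S)-2,2-dimethyl-5-[2-oxo-4-(trimethylsilyl)but-3-yn-1-yl]-1,3-dioxolan-4-one | C[Si](C)(C)C#CC(=O)C[C@@H]1OC(C)(C)OC1=O | intermediate
8 | (Z)-heptadec-10-enylmagnesium bromide | CCCCCC/C=C\CCCCCCCCC[Mg]Br | intermediate
9 | bromomagnesium (3R,13Z)-3-{[(4S)-2,2-dimethyl-5-oxo-1,3-dioxolan-4-yl]methyl}-1-(trimethylsilyl)icos-13-en-1-yn-3-olate | CCCCCC/C=C\CCCCCCCCC[C@](O[Mg]Br)(C#C[Si](C)(C)C)C[C@@H]1OC(C)(C)OC1=O | intermediate
10 | (3S,5R)-5-[(Z)-heptadec-10-en-1-yl]-3-hydroxy-5-[(trimethylsilyl)ethynyl]oxolan-2-one (chain and hydroxyl cis) | CCCCCC/C=C\CCCCCCCCC[C@]1(C#C[Si](C)(C)C)C[C@H](O)C(=O)O1 | intermediate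
11 | (3S,5R)-5-[(Z)-heptadec-10-en-1-yl]-3-hydroxy-5-(iodoethynyl)oxolan-2-one | CCCCCC/C=C\CCCCCCCCC[C@]1(C#CI)C[C@H](O)C(=O)O1 | intermediate
12 | (3S,5R)-5-[(Z)-heptadec-10-en-1-yl]-3-hydroxy-5-[(Z)-2-iodoethenyl]oxolan-2-one | CCCCCC/C=C\CCCCCCCCC[C@]1(/C=C\I)C[C@H](O)C(=O)O1 | intermediate
13 | lithium (3S,5R)-5-[(Z)-heptadec-10-en-1-yl]-5-[(Z)-2-lithioethenyl]-2-oxooxolan-3-olate | CCCCCC/C=C\CCCCCCCCC[C@]1(/C=C\[Li])C[C@H](O[Li])C(=O)O1 | intermediate
14 | dilithium (1R,4R,6S)-4-[(Z)-heptadec-10-en-1-yl]-7-oxabicyclo[2.2.1]hept-2-ene-1,6-bis(olate) (6-olate exo) | CCCCCC/C=C\CCCCCCCCC[C@]12C=C[C@@](O[Li])(O2)[C@@H](O[Li])C1 | intermediate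
15 | (4R,6S)-4-[(Z)-heptadec-10-en-1-yl]-4,6-dihydroxycyclohex-2-en-1-one (hydroxyls cis) | CCCCCC/C=C\CCCCCCCCC[C@]1(O)C=CC(=O)[C@@H](O)C1 | target

**Step count**

Total step count: 8. Longest linear sequence: 6 steps (steps 3, 4, 5, 6, 7, 8 from compound 4; the chain branch 1 → 2 → 3 joins at step 5 and is equally long).

**Steps most likely to fail**

Step 8 (the labelled step). What may go wrong: t-BuLi adds to the lactone carbonyl before the exchange is complete; the alkenyllithium is quenched by proton transfer and gives the de-iodinated ethenyl lactone; or the transannular addition is too slow because of strain and the anion decomposes on warming. The fallback uses known chemistry and closes the same C1–C2 bond at the aldehyde oxidation level. It sets out from 12. Silylation (TBSOTf, 2,6-lutidine, CH2Cl2, −78 °C) should give (3S,5R)-3-[(tert-butyldimethylsilyl)oxy]-5-[(Z)-heptadec-10-en-1-yl]-5-[(Z)-2-iodoethenyl]oxolan-2-one F1. Reduction with i-Bu2AlH (CH2Cl2, −78 °C) should give the corresponding lactol, (3S,5R)-3-[(tert-butyldimethylsilyl)oxy]-5-[(Z)-heptadec-10-en-1-yl]-5-[(Z)-2-iodoethenyl]oxolan-2-ol F2, which equilibrates with its γ-hydroxy aldehyde. A Nozaki–Hiyama–Kishi reaction (CrCl2, NiCl2 cat., DMF/THF, rt; divalent chromium, catalytic divalent nickel) should add the alkenyl iodide to the aldehyde and give (4R,6S)-6-[(tert-butyldimethylsilyl)oxy]-4-[(Z)-heptadec-10-en-1-yl]cyclohex-2-ene-1,4-diol F3 as a mixture of C1 epimers. MnO2 (CH2Cl2, rt) should oxidise the secondary allylic alcohol selectively to (4R,6S)-6-[(tert-butyldimethylsilyl)oxy]-4-[(Z)-heptadec-10-en-1-yl]-4-hydroxycyclohex-2-en-1-one F4. HF·pyridine (THF, 0 °C) removes the silyl group, and the fallback comes back to the route at 15.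

Step 5. What may go wrong: the facial selectivity of the 1,3-induction is low or opposite to the model (the acylal oxygen is a weak donor), or the basic alkyl Grignard reagent enolises 7 and triggers β-elimination of the C6 oxygen. The fallback makes the two C–C bonds at C4 in the opposite order, which turns the same facial preference into the opposite C4 configuration and replaces the basic alkyl nucleophile at the sensitive stage by a much less basic acetylide. It sets out from 5 and 8. Iron-catalysed acylation of the Grignard reagent (Fe(acac)3 cat., THF, −78 °C) should give (5S)-2,2-dimethyl-5-[(Z)-2-oxononadec-12-en-1-yl]-1,3-dioxolan-4-one F5. Lithium (trimethylsilyl)acetylide (THF, −78 °C to rt) should add to the ketone to give lithium (3R,13Z)-3-{[(4S)-2,2-dimethyl-5-oxo-1,3-dioxolan-4-yl]methyl}-1-(trimethylsilyl)icos-13-en-1-yn-3-olate F6, which lactonises with loss of acetone as in step 5. The fallback comes back to the route at 10, the C4 epimers again being separated at that stage.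

Step 7. What may go wrong: diimide also saturates the chain alkene, or reduces the iodoalkene further. The fallback replaces diimide by hydroboration and protonolysis, using a hindered dialkylborane that discriminates strongly between a 1-iodoalkyne and an internal cis alkene. It sets out from 11. Dicyclohexylborane (2.2 equiv, THF, 0 °C; the first equivalent is consumed by the hydroxyl) should add syn to give (3S,5R)-5-[(Z)-2-(dicyclohexylboranyl)-2-iodoethenyl]-3-[(dicyclohexylboranyl)oxy]-5-[(Z)-heptadec-10-en-1-yl]oxolan-2-one F7. Protonolysis of the C–B bond with AcOH (retention) and aqueous work-up bring the fallback back to the route at 12.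

**Further compounds**

F1 | step 8 | (3S,5R)-3-[(tert-butyldimethylsilyl)oxy]-5-[(Z)-heptadec-10-en-1-yl]-5-[(Z)-2-iodoethenyl]oxolan-2-one | CCCCCC/C=C\CCCCCCCCC[C@]1(/C=C\I)C[C@H](O[Si](C)(C)C(C)(C)C)C(=O)O1
F2 | step 8 | (3S,5R)-3-[(tert-butyldimethylsilyl)oxy]-5-[(Z)-heptadec-10-en-1-yl]-5-[(Z)-2-iodoethenyl]oxolan-2-ol (both anomers) | CCCCCC/C=C\CCCCCCCCC[C@]1(/C=C\I)C[C@H](O[Si](C)(C)C(C)(C)C)C(O)O1
F3 | step 8 | (4R,6S)-6-[(tert-butyldimethylsilyl)oxy]-4-[(Z)-heptadec-10-en-1-yl]cyclohex-2-ene-1,4-diol (both C1 epimers) | CCCCCC/C=C\CCCCCCCCC[C@]1(O)C=CC(O)[C@@H](O[Si](C)(C)C(C)(C)C)C1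
F4 | step 8 | (4R,6S)-6-[(tert-butyldimethylsilyl)oxy]-4-[(Z)-heptadec-10-en-1-yl]-4-hydroxycyclohex-2-en-1-one | CCCCCC/C=C\CCCCCCCCC[C@]1(O)C=CC(=O)[C@@H](O[Si](C)(C)C(C)(C)C)C1
F5 | step 5 | (5S)-2,2-dimethyl-5-[(Z)-2-oxononadec-12-en-1-yl]-1,3-dioxolan-4-one | CCCCCC/C=C\CCCCCCCCCC(=O)C[C@@H]1OC(C)(C)OC1=O
F6 | step 5 | lithium (3R,13Z)-3-{[(4S)-2,2-dimethyl-5-oxo-1,3-dioxolan-4-yl]methyl}-1-(trimethylsilyl)icos-13-en-1-yn-3-olate | CCCCCC/C=C\CCCCCCCCC[C@](O[Li])(C#C[Si](C)(C)C)C[C@@H]1OC(C)(C)OC1=O
F7 | step 7 | (3S,5R)-5-[(Z)-2-(dicyclohexylboranyl)-2-iodoethenyl]-3-[(dicyclohexylboranyl)oxy]-5-[(Z)-heptadec-10-en-1-yl]oxolan-2-one | CCCCCC/C=C\CCCCCCCCC[C@]1(/C=C(\I)B(C2CCCCC2)C2CCCCC2)C[C@H](OB(C2CCCCC2)C2CCCCC2)C(=O)O1
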